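A direct plan would esterify an ortho-iodophenol to the aryl iodide A1 (phenol tiglate, benzylic isobutyrate), couple A1 with a C3 allene and an isobutyrate salt under palladium catalysis to the 2-arylallyl isobutyrate A2, and end with a catalyst-controlled asymmetric epoxidation of A2. Its weakest steps would be the epoxidation of the 1,1-disubstituted alkene (faces that differ only by aryl against CH2O-acyl), the three-component arylpalladation (a gas and a weak carboxylate nucleophile beside a base-labile aryl ester, with Heck and diene pathways in competition), and the separate isobutyrylation of the benzylic alcohol, which would add a step without adding complexity.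

In thymol numbering (C7 benzylic CH2, C8 quaternary oxirane carbon, C9 oxirane CH2, C10 acyloxymethyl carbon), the route cuts the C9–O bond of the oxirane and the O10 ester and arrives at a prochiral 2-arylglycerol: C8 carries two enantiotopic CH2OH arms, of which the target keeps one as an isobutyrate and closes the other into the oxirane. A lipase with isobutyric anhydride would esterify the benzylic C7–OH and one arm in a single operation, setting the only stereocentre and installing both isobutyrates. C8 comes from aryllithium addition to a symmetrical C3 ketone, so no alkene is made or epoxidised, no allene coupling is run, and no separate isobutyrylation remains.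

Key step: step 4

Remark on the chemistry: which enantiotopic arm a given lipase acylates is found by screening; the route is written for an enzyme that takes the pro-R arm.

Step 1
Reactants: 1 2-bromo-5-(hydroxymethyl)phenol; 2 2,2-dimethyl-1,3-dioxan-5-one
Product: 4 5-[2-hydroxy-4-(hydroxymethyl)phenyl]-2,2-dimethyl-1,3-dioxan-5-ol, via trilithiated aryl species 3 (not isolated)
Conditions: n-BuLi (2.05 equiv), THF, −78 °C; t-BuLi (2.1 equiv), −78 °C; then 2 (1.2 equiv), −78 → 0 °C; aq. NH4Cl
Reagents that add atoms: 2,2-dimethyl-1,3-dioxan-5-one (2), CC1(C)OCC(=O)CO1; n-butyllithium, [Li]CCCC and tert-butyllithium, [Li]C(C)(C)C (lithium of 3 only)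
Why: Deprotonation of both hydroxyl groups and bromine–lithium exchange should give an ortho-lithiated lithium phenoxide that adds 1,2 to the symmetrical ketone (organolithium addition to a ketone), which forms the aryl–C8 bond and leaves C8 with two identical CH2O arms, so no stereocentre arises.

Step 2
Reactants: 4 5-[2-hydroxy-4-(hydroxymethyl)phenyl]-2,2-dimethyl-1,3-dioxan-5-ol; 5 tigloyl chloride, (E)-2-methylbut-2-enoyl chloride
Product: 6 2-(5-hydroxy-2,2-dimethyl-1,3-dioxan-5-yl)-5-(hydroxymethyl)phenyl (E)-2-methylbut-2-enoate
Conditions: 5 (1.05 equiv), 1 M aq. NaOH (1.1 equiv), Bu4NHSO4 (5 mol %), CH2Cl2, 0 °C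
Reagents that add atoms: tigloyl chloride (5), C/C=C(\C)C(=O)Cl
Why: Schotten–Baumann acylation under phase transfer, in which dilute hydroxide ionises only the phenol, so the phenoxide is acylated while the primary benzylic and the tertiary hydroxyl groups stay free, and the absence of an amine base should keep the (E) geometry of the acyl group.

Step 3
Reactants: 6 2-(5-hydroxy-2,2-dimethyl-1,3-dioxan-5-yl)-5-(hydroxymethyl)phenyl (E)-2-methylbut-2-enoate
Product: 7 5-(hydroxymethyl)-2-(1,2,3-trihydroxypropan-2-yl)phenyl (E)-2-methylbut-2-enoate
Conditions: AcOH/H2O/THF (3:1:1), 30 °C; evaporation with toluene below 30 °C; used at once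
Reagents that add atoms: none
Why: Acid-catalysed hydrolysis of the isopropylidene acetal of a 1,3-diol, mild enough for the hindered conjugated aryl ester, should free both CH2OH arms on the still prochiral C8, and immediate use limits aryl-to-alkyl acyl shift.

Step 4
Reactants: 7 5-(hydroxymethyl)-2-(1,2,3-trihydroxypropan-2-yl)phenyl (E)-2-methylbut-2-enoate; 8 isobutyric anhydride
Product: 9 2-[(2R)-1,2-dihydroxy-3-(2-methylpropanoyloxy)propan-2-yl]-5-[(2-methylpropanoyloxy)methyl]phenyl (E)-2-methylbut-2-enoate
Conditions: immobilised Candida antarctica lipase B (Novozym 435), 8 (2.1 equiv), MeCN, 0–5 °C, conversion followed by HPLC; filtration, cold aq. NaHCO3 wash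
Reagents that add atoms: isobutyric anhydride (8), CC(C)C(=O)OC(=O)C(C)C
Why: The active-site serine of the lipase is acylated by 8 to an isobutyryl-enzyme that hands its acyl group to primary hydroxyl groups only, so the benzylic C7–OH is esterified without stereochemical consequence and, of the two enantiotopic CH2OH arms on C8, the chiral binding site takes one. The closest known reaction type is the lipase desymmetrisation of prochiral 2-substituted propane-1,3-diols and 2-substituted glycerols by acyl transfer from anhydrides or enol esters. No ring is closed; the single new stereocentre C8 is fixed by the enzyme alone, and acylation of the pro-R arm gives (R)-9, which becomes the (R)-oxirane once the other arm is closed. The step needs primary over tertiary hydroxyl selectivity (tertiary alcohols are not acylated by lipases), survival of the aryl tiglate (an α-branched conjugated acyl group forms an acyl-enzyme only very slowly and is shielded by the ortho quaternary carbon), and mono- over bis-acylation of the glycerol unit, which the 2.1 equiv of 8 should secure. Any third acylation should fall mainly on the minor enantiomer, whose free arm is the one the enzyme prefers, and so should raise the enantiomeric purity of 9. The cold, base-free medium should keep uncatalysed acylation and racemising acyl shifts slow.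

Step 5
Reactants: 9 2-[(2R)-1,2-dihydroxy-3-(2-methylpropanoyloxy)propan-2-yl]-5-[(2-methylpropanoyloxy)methyl]phenyl (E)-2-methylbut-2-enoate
Product: 11 2-[(2R)-2-[(2-methylpropanoyloxy)methyl]oxiran-2-yl]-5-[(2-methylpropanoyloxy)methyl]phenyl (E)-2-methylbut-2-enoate (target), via primary mesylate 10 (not isolated)
Conditions: MsCl (1.1 equiv), Et3N (1.5 equiv), CH2Cl2, −30 °C; then DBU (2.0 equiv), −30 → 20 °C; Et3N-deactivated silica
Reagents that add atoms: methanesulfonyl chloride, CS(=O)(=O)Cl (mesyl group of 10 only)
Why: Sulfonylation of the only primary hydroxyl group and intramolecular Williamson closure (3-exo-tet) by the tertiary alkoxide should form the C9–O bond without touching the C8–O bond, so the configuration set in step 4 is carried unchanged into the (R)-oxirane, and the non-nucleophilic amidine base should spare the three esters.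

Compound list
1 | 2-bromo-5-(hydroxymethyl)phenol | OCc1ccc(Br)c(O)c1 | starting material
2 | 2,2-dimethyl-1,3-dioxan-5-one | CC1(C)OCC(=O)CO1 | starting material
3 | trilithiated aryl species, lithium [4-lithio-3-(lithiooxy)phenyl]methanolate (not isolated) | [Li]OCc1ccc([Li])c(O[Li])c1 | intermediate
4 | 5-[2-hydroxy-4-(hydroxymethyl)phenyl]-2,2-dimethyl-1,3-dioxan-5-ol | CC1(C)OCC(O)(CO1)c1ccc(CO)cc1O | intermediate
5 | tigloyl chloride, (E)-2-methylbut-2-enoyl chloride | C/C=C(\C)C(=O)Cl | starting material
6 | 2-(5-hydroxy-2,2-dimethyl-1,3-dioxan-5-yl)-5-(hydroxymethyl)phenyl (E)-2-methylbut-2-enoate | C/C=C(\C)C(=O)Oc1cc(CO)ccc1C1(O)COC(C)(C)OC1 | intermediate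
7 | 5-(hydroxymethyl)-2-(1,2,3-trihydroxypropan-2-yl)phenyl (E)-2-methylbut-2-enoate | C/C=C(\C)C(=O)Oc1cc(CO)ccc1C(O)(CO)CO | intermediate
8 | isobutyric anhydride | CC(C)C(=O)OC(=O)C(C)C | starting material
9 | 2-[(2R)-1,2-dihydroxy-3-(2-methylpropanoyloxy)propan-2-yl]-5-[(2-methylpropanoyloxy)methyl]phenyl (E)-2-methylbut-2-enoate | C/C=C(\C)C(=O)Oc1cc(COC(=O)C(C)C)ccc1[C@](O)(COC(=O)C(C)C)CO | intermediate
10 | 2-[(2S)-2-hydroxy-1-(methylsulfonyloxy)-3-(2-methylpropanoyloxy)propan-2-yl]-5-[(2-methylpropanoyloxy)methyl]phenyl (E)-2-methylbut-2-enoate (not isolated) | C/C=C(\C)C(=O)Oc1cc(COC(=O)C(C)C)ccc1[C@](O)(COC(=O)C(C)C)COS(C)(=O)=O | intermediate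
11 | 2-[(2R)-2-[(2-methylpropanoyloxy)methyl]oxiran-2-yl]-5-[(2-methylpropanoyloxy)methyl]phenyl (E)-2-methylbut-2-enoate | C/C=C(\C)C(=O)Oc1cc(COC(=O)C(C)C)ccc1[C@]1(COC(=O)C(C)C)CO1 | target

Total step count: 5. Longest linear sequence: 5.

Steps most likely to fail

Step 4. The lipase may discriminate poorly between the two enantiotopic arms or acylate the wrong one, because the ortho-substituted aryl group may fit badly in the alcohol pocket; acyl shifts during the reaction would further erode the purity. The fallback sets out from 7 and is a non-enzymatic desymmetrisation by enantioselective sulfonylation of the 1,2-diol unit. Cu(OTf)2 with a C2-symmetric bis(oxazoline) ligand (Ph-BOX, enantiomer chosen so that the pro-S arm reacts), TsCl and Na2CO3 in MeCN at 0 °C would give the monotosylate 2-[(2S)-1,2-dihydroxy-3-(4-methylbenzenesulfonyloxy)propan-2-yl]-5-(hydroxymethyl)phenyl (E)-2-methylbut-2-enoate F1. Isobutyric anhydride and pyridine in CH2Cl2 would then esterify both remaining primary hydroxyl groups to 2-[(2S)-2-hydroxy-1-(2-methylpropanoyloxy)-3-(4-methylbenzenesulfonyloxy)propan-2-yl]-5-[(2-methylpropanoyloxy)methyl]phenyl (E)-2-methylbut-2-enoate F2. DBU in CH2Cl2 would close the oxirane, which comes back to the route at 11.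

Step 5. Once DBU is added, the tigloyl group may shift from the phenol oxygen to the tertiary alkoxide and the freed phenoxide may attack the sulfonate carbon; an acyl shift across the glycerol unit before the mesylate is in place would racemise the material. The fallback sets out from 9 and is a base-free cyclodehydration of the 1,2-diol (Mitsunobu conditions: PPh3 and diisopropyl azodicarboxylate, toluene, 0 °C). The primary C9–OH would be activated as an alkoxyphosphonium ion and displaced by the tertiary hydroxyl group. No new isolated compound would be made on this way (F0), and it comes back to the route at 11.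

Step 1. Bromine–lithium exchange may stay incomplete on the sparingly soluble dilithium salt, and the strongly basic trilithiated species may enolise ketone 2 instead of adding to it. The fallback sets out from 1 and masks the phenol alone (BnBr, K2CO3, acetone) as [3-(benzyloxy)-4-bromophenyl]methanol F3. n-BuLi (2.1 equiv, THF, −78 °C), transmetalation with anhydrous CeCl3 and addition of 2 would give 5-[2-(benzyloxy)-4-(hydroxymethyl)phenyl]-2,2-dimethyl-1,3-dioxan-5-ol F4 through a less basic organocerium reagent. Hydrogenolysis (H2, Pd/C, EtOAc) would come back to the route at 4.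

Further compounds
F1 | step 4 | 2-[(2S)-1,2-dihydroxy-3-(4-methylbenzenesulfonyloxy)propan-2-yl]-5-(hydroxymethyl)phenyl (E)-2-methylbut-2-enoate | C/C=C(\C)C(=O)Oc1cc(CO)ccc1[C@](O)(CO)COS(=O)(=O)c1ccc(C)cc1
F2 | step 4 | 2-[(2S)-2-hydroxy-1-(2-methylpropanoyloxy)-3-(4-methylbenzenesulfonyloxy)propan-2-yl]-5-[(2-methylpropanoyloxy)methyl]phenyl (E)-2-methylbut-2-enoate | C/C=C(\C)C(=O)Oc1cc(COC(=O)C(C)C)ccc1[C@](O)(COC(=O)C(C)C)COS(=O)(=O)c1ccc(C)cc1
F0 | step 5 | none | none
F3 | step 1 | [3-(benzyloxy)-4-bromophenyl]methanol | OCc1ccc(Br)c(OCc2ccccc2)c1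
F4 | step 1 | 5-[2-(benzyloxy)-4-(hydroxymethyl)phenyl]-2,2-dimethyl-1,3-dioxan-5-ol | CC1(C)OCC(O)(CO1)c1ccc(CO)cc1OCc1ccccc1
A1 | direct plan | 2-iodo-5-[(2-methylpropanoyloxy)methyl]phenyl (E)-2-methylbut-2-enoate | C/C=C(\C)C(=O)Oc1cc(COC(=O)C(C)C)ccc1I
A2 | direct plan | 2-[3-(2-methylpropanoyloxy)prop-1-en-2-yl]-5-[(2-methylpropanoyloxy)methyl]phenyl (E)-2-methylbut-2-enoate | C/C=C(\C)C(=O)Oc1cc(COC(=O)C(C)C)ccc1C(=C)COC(=O)C(C)C
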